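- If a catalyst needs time to wake, an order measured at a fixed amount of product depends on how far the waking has gone by then, so I read one time from the runs.

in all of them: coupling partner 0.250 M

| run | substrate | free catalyst | time |
|---|---|---|---|
| Sunday's | 0.100 M | 0.00500 M |  |
| Saturday's | 0.300 M | 0.00500 M |  |
| Friday's | 0.100 M | 0.0100 M |  |
| Wednesday's | 0.100 M | 0.00500 M | 180 s |

| Sunday's run: time / s | Sunday's run: [product] / M | Saturday's run: time / s | Saturday's run: [product] / M | Friday's run: time / s | Friday's run: [product] / M |
|---|---|---|---|---|---|
| 2.4 | 0 | 2.4 | 0.0042 | 2.4 | 1 × 10⁻⁴ |
| 3.8 | 0.0030 | 3.8 | 0.0085 | 3.8 | 0.0059 |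
| 6.0 | 0.0056 | 6.0 | 0.0188 | 6.0 | 0.0095 |
| 9.5 | 0.0143 | 9.5 | 0.0372 | 9.5 | 0.0223 |
| 15 | 0.0233 | 15 | 0.0671 | 15 | 0.0386 |
| 24 | 0.0392 | 24 | 0.1042 | 24 | 0.0585 |
| 38 | 0.0581 | 38 | 0.1441 | 38 | 0.0749 |
| 60 | 0.0760 | 60 | 0.1765 | 60 | 0.0889 |

(scatter of a reading: 0.001 M)

- the power of [free catalyst] that the first rate follows, about the charge of the Sunday's run; measure it at two percent of substrate made into product
- the power of [substrate] that the first rate follows, about the charge of the Sunday's run; measure it at two percent of substrate made into product (one fixed amount of product, the same in the runs compared)
- product in the Wednesday's run at 180 s, as a share of the substrate charged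
- which of these the readings show (the catalyst wakes slowly / the product binds the second partner / a little impurity takes part of the catalyst at once)

- Overall: substrate + coupling partner -> product, with free catalyst as catalyst.
- Constant volume, constant temperature.
- "The second partner" is coupling partner.
- An order is taken over about fifteen percent of the charge, up and down.

- I draw the integrated second-order line for [substrate] and [coupling partner] through the last two readings of Sunday's run: it stands at 4.04 /M at 38 s and at 7.10 /M at 60 s, a slope of 0.139 /M/s.
- The time by which this line starts late I call the wake lag L, the usual induction period: 9.00 s.
- I take the rate as a constant A, proportional to [substrate], times the awake share of the catalyst, which climbs with time constant L.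
- The upper bound comes from times long past L: the share is whole, and the order in [substrate] is 1.
- The lower bound comes from times far short of L: the share grows with time and product with its square, so the rate at fixed product follows the square root of A, an order of 0.5.
- Joining from the lower end, I expand the same expression and get 0.5 plus t/(6L), where t is the time at which the fixed product is reached.
- Sunday's product reads 0 M at 2.4 s and 0.0056 M at 6.0 s, so I put the two-percent point between those times; the reading between them, 0.0030 M at 3.8 s, stands too near the two-percent amount for its scatter of 0.001 M to place it on one side, so I don't use it as an edge, and my bracket for the order in [substrate] tightens to 0.544 to 0.611.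
- The forecast gives 0.5 for [substrate], 0.55 for the catalyst, 98% for Wednesday's run and "the catalyst wakes slowly", holding that "the catalyst is still waking"; its order in [substrate] lies below my bracket.
- The flask gives 0.61 for [substrate], at the top edge of my bracket and above the forecast, with 0.53 for the catalyst, 97.8% for Wednesday's run and "the catalyst wakes slowly".

    2 active catalyst ⇌ catalyst dimer, settled at all times (40.60 /M)
    active catalyst + substrate + coupling partner → product + active catalyst (33.60 /M²/s)
    free catalyst → active catalyst (0.1310 /s)

- In Sunday's run, my reading puts the two-percent point by 6.0 s, which is 0.667 of L, so the catalyst is still waking there, and the order in [substrate] stands at 0.61 against 1.0 in the same run without the slow step. In Wednesday's run, L is 5.00% of the 180 s asked, and the share of product is 97.8% with the slow step and 98.1% without it.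

The earlier runs and the new flask were generated by integration for an exercise.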